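## Structural features

Compound 17 is a macrocyclic bis(bibenzyl). Four benzene rings, lettered here A (methoxy ring), B (meta-linked ring), C (hydroxylated ring) and D (para-linked ring), are tied into one 18-membered ring by two diaryl ether oxygens (A–O–B and C–O–D) and two CH2CH2 bridges (B–C and D–A). Ring A is 1,2,3-trisubstituted: its ether carbon C2 is wedged between the methoxy-bearing carbon and the carbon that carries the bridge to ring D. Ring B is 1,3-linked and ring D is 1,4-linked. Ring C carries the bridge, the ether oxygen meta to it, and a free hydroxyl para to the bridge and ortho to the ether. There is no stereocentre, so nothing has to be set or guarded against epimerisation. The fragile parts are the electron-rich ring C with its free phenol in the target and, in the intermediates, the aryl iodide, the benzyl ether (which must outlive an alkene reduction) and the base-sensitive 1,2-diketone. The real difficulties are the entropic cost of closing an 18-membered ring and the formation of the doubly ortho-flanked C–O bond on ring A. The feature used is that C2 of ring A is ortho to the benzylic carbon of the D–A bridge. At the 1,2-dione oxidation level that carbon is a carbonyl that activates a fluoride on C2 for addition–elimination, has no α-hydrogen, and is afterwards reduced to the CH2CH2 bridge itself.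

## Logic of the disconnections

17 ⇒ 16. No skeletal bond is cut. The two methylene carbons of the D–A bridge are raised to carbonyl groups and the ring C hydroxyl is benzylated. The carbonyl next to ring A is what makes C2 of ring A electrophilic, and the benzyl group silences the second phenol. The demand on the forward step is that one hydrogenation must take both benzylic carbonyls down to CH2 and cleave the benzyl ether, while sparing the diaryl ethers and the methyl ether.

16 ⇒ 15. The bond between C2 of ring A and the ring B oxygen is cut, which opens the 18-membered ring. This is the most hindered bond of the skeleton and the only one that the adjacent carbonyl can activate. The gain is an acyclic precursor that already holds every carbon. The forward step must favour ring closure over chain growth, displace fluoride and not the aryloxy group para to the other carbonyl on ring D, and leave the diketone intact under base.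

15 ⇒ 14. Only the O–H of ring B is changed, to an O–Si bond. The nucleophile should stay masked through the metal-catalysed steps and be released last, without base, so that no phenoxide meets the activated fluoride at preparative concentration. The forward step needs a cleavage that is orthogonal to the benzyl ether.

14 ⇒ 13. The two carbonyl groups are traced back to a C≡C bond. A diketone would not survive ylide or cross-coupling chemistry, whereas a diaryl alkyne is inert and easy to assemble. The forward oxidation must not touch the benzylic CH2 groups or the ethers.

13 ⇒ 10 + 12. The bond between the alkyne carbon and ring D is cut. This joins the large iodide fragment and the small ring A alkyne convergently. The forward coupling must engage the C–I bond only and leave the C–F bond alone.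

12 ⇒ 11. The terminal alkyne carbon is removed, leaving an aldehyde. The forward step is a one-carbon homologation that must not displace the ortho fluoride.

10 ⇒ 9 ⇒ 5 (through 8) + 7. The B–C bridge is first desaturated and the C=C bond is then cut between the two bridge carbons. This divides the iodide fragment into a ring C–D unit and a ring B unit. Olefin geometry is irrelevant because the double bond is reduced. The reduction must spare the aryl iodide and the benzyl ether, which rules out palladium and hydrogen at this point.

5 ⇒ 4 ⇒ 3 and 7 ⇒ 6. These are functional group changes only: phosphonium salt from alcohol from aldehyde, and silyl ether from phenol.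

3 ⇒ 1 + 2. The C–O bond between ring D and the ring C oxygen is cut. The forward coupling must form the ether ortho to a benzyloxy group at a temperature low enough for the iodide on ring D to survive.

## Other disconnections considered

Alternative 1: The cut runs through ring C itself. Two of its C–C bonds are disconnected, so that ring C arises from two partners: the 1-dimethylamino-3-silyloxy diene A2, which carries the ring D aryloxy group, and the ethynyl ketone A3, which already holds rings A and B.
- Forward key step: a [4+2] cycloaddition of A2 with A3 in which the amino-bearing diene terminus bonds to the acyl-bearing alkyne carbon. Loss of dimethylamine then aromatises the adduct to A1, with silyloxy, aryloxy and acyl groups in the 1,2,4 pattern of ring C.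
- In its favour: the regiochemistry follows from the push–pull polarisation of both partners, and no copper-mediated coupling at an ortho-alkoxy phenol is needed. The hindered A–B ether would be made beforehand intermolecularly on an aldehyde-activated fluoroarene. On that bond the alternative is the better plan, because no dilution is required.
- Against it here: A2 is a hydrolytically sensitive diene that must be made with the aryloxy substituent already in place. The ynone A3 has an acidic methylene between its carbonyl and ring B, so the amine released on aromatisation could isomerise it or add to it. A1 is still acyclic, its B–C bridge carries a ketone that has to be removed, and the D–A bridge must still be built from the ester and the masked aldehyde. A separate macrocyclisation and several redox adjustments therefore follow.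
- Comparison: structurally, the de novo arene synthesis solves a substitution problem that the purchase of 1 already solves. Mechanistically, a polarised cycloaddition is as predictable as an SNAr reaction, so the two are equal there. In step economy the chosen plan is ahead, because its key step closes the macrocycle and the alternative's does not.

Alternative 2: The cut is the C–O bond between ring C and the ring D oxygen. The precursor A5 has ring C as a 2,6-dibromophenol and ring D as a 2,6-dichlorophenol, with both bridges and the A–B ether in place.
- Forward key step: Tl(NO3)3 (trivalent thallium) in methanol oxidises the dibromophenol. The ring D phenol oxygen adds to a bromine-bearing ortho carbon, and reductive work-up with zinc rearomatises with loss of that bromine to give A4.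
- In its favour: it follows the presumed biosynthetic logic, and ether formation and ring closure coincide, as in the chosen plan (equal). A5 has saturated bridges and no base-sensitive diketone, which is a point where the alternative is the better. The three remaining halogens could leave in one hydrogenolysis, matching the single finishing step of the chosen route (equal).
- Against it here: it needs a stoichiometric, highly toxic thallium salt. Four halogen atoms must be installed only to be removed. The discrimination between the two phenols rests on the halogen pattern alone, and oxidative macrocyclisations of this type must compete with intermolecular coupling and solvent capture. The hindered A–B ether still has to be made earlier.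
- Comparison: the chosen plan uses K2CO3 and an activating group that ends up as part of the skeleton. Its selectivity rests on the element effect of fluoride and not on blocking atoms. Overall step counts should be similar.

Alternative 3: Both CH2–CH2 bonds are cut. Each is traced to a CH2–S–CH2 unit in the 20-membered bis-sulfide A7, which would come from the bis(bromomethyl) A–B ether A8 and the bis(sulfanylmethyl) C–D ether A9.
- Forward key step: irradiation of A7 in P(OMe)3 breaks the C–S bonds, the phosphite takes up sulfur as the thiophosphate, and recombination of the benzylic radical pairs forms both bibenzyl bonds to give A6. BCl3 would then remove the isopropyl group.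
- In its favour: both diaryl ethers are made early by intermolecular reactions. Thiolate alkylation is one of the most forgiving macrocyclisations and closes a larger ring. On the ring-closing event the alternative is the better, and it avoids any conflict between alkene reduction and protecting groups. It is highly convergent, so its step count should be equal or lower.
- Against it here: A8 and A9 are both unsymmetrical, so the twofold alkylation can pair their ends in two ways and give either A7 or its crossed constitutional isomer unless the sulfides are built one at a time. Photochemical extrusion at high dilution is hard to scale. Two extrusions must both succeed without radical escape. The final step needs BCl3 to tell an isopropyl ether from a methyl ether.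
- Comparison: the chosen plan fixes the connectivity unambiguously, because each bond is made between uniquely functionalised partners. It uses only thermal, scalable steps, but accepts a harder ring closure.

Key step: step 11

Remarks on the chemistry:
- Stilbene 9 is taken as an E/Z mixture, since both isomers converge in step 6.
- An atom-by-atom comparison of 15, 16 and 17 shows identical connectivity apart from the bond made in step 11 and the groups changed in step 12. The ring closed has 18 members.
- Three design choices shape the precursor. The ring B phenol is carried as a triisopropylsilyl ether and freed under buffered fluoride. The B–C bridge is saturated by diimide while the iodide and the benzyl ether are present. The benzyl group on ring C is kept, so that it falls in the final hydrogenolysis.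

## Route

Step 1
Reactants: 1 4-(benzyloxy)-3-hydroxybenzaldehyde; 2 (4-iodophenyl)boronic acid
Product: 3 4-(benzyloxy)-3-(4-iodophenoxy)benzaldehyde
Conditions: Cu(OAc)2 (2 equiv), pyridine, 4 Å MS, CH2Cl2, dry air, rt
Reagents that add atoms: none
Why: Chan–Lam oxidative O-arylation; the phenoxide and the aryl group meet on copper and reductive elimination forms the diaryl ether at room temperature, where divalent copper does not insert into the C–I bond, and the aldehyde is a spectator.

Step 2
Reactants: 3 4-(benzyloxy)-3-(4-iodophenoxy)benzaldehyde
Product: 4 [4-(benzyloxy)-3-(4-iodophenoxy)phenyl]methanol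
Conditions: NaBH4, MeOH/THF, 0 °C
Reagents that add atoms: none
Why: Hydride reduction of an aryl aldehyde; the aryl iodide and the ethers are inert to borohydride.

Step 3
Reactants: 4 [4-(benzyloxy)-3-(4-iodophenoxy)phenyl]methanol
Product: 5 {[4-(benzyloxy)-3-(4-iodophenoxy)phenyl]methyl}triphenylphosphonium bromide
Conditions: PPh3·HBr, MeCN, reflux
Reagents that add atoms: triphenylphosphine hydrobromide, [Br-].c1ccc(cc1)[PH+](c1ccccc1)c1ccccc1
Why: Direct conversion of an electron-rich benzylic alcohol into its phosphonium salt; the para-benzyloxy group assists ionisation of the protonated alcohol and triphenylphosphine captures the benzylic electrophile, under acid mild enough for the benzyl ether.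

Step 4
Reactants: 6 3-hydroxybenzaldehyde
Product: 7 3-{[tri(propan-2-yl)silyl]oxy}benzaldehyde
Conditions: TIPSCl, imidazole, DMF, rt
Reagents that add atoms: chlorotri(propan-2-yl)silane, CC(C)[Si](Cl)(C(C)C)C(C)C
Why: Standard O-silylation of a phenol; the bulky triisopropylsilyl group is chosen to withstand ylide base, aqueous acetate at reflux and the cross-coupling, and to be removable without touching the benzyl ether.

Step 5
Reactants: 5 {[4-(benzyloxy)-3-(4-iodophenoxy)phenyl]methyl}triphenylphosphonium bromide; 7 3-{[tri(propan-2-yl)silyl]oxy}benzaldehyde
Product: 9 [3-{2-[4-(benzyloxy)-3-(4-iodophenoxy)phenyl]ethenyl}phenoxy]tri(propan-2-yl)silane (E/Z mixture), via phosphonium ylide 8 (not isolated)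
Conditions: NaHMDS, THF, 0 °C; then 7, 0 °C to rt
Reagents that add atoms: none
Why: Wittig olefination with a semi-stabilised benzylic ylide; the amide base forms the ylide without halogen–metal exchange at the iodide or attack at silicon, and the mixed olefin geometry is of no consequence.

Step 6
Reactants: 9 [3-{2-[4-(benzyloxy)-3-(4-iodophenoxy)phenyl]ethenyl}phenoxy]tri(propan-2-yl)silane (E/Z mixture)
Product: 10 [3-{2-[4-(benzyloxy)-3-(4-iodophenoxy)phenyl]ethyl}phenoxy]tri(propan-2-yl)silane
Conditions: TsNHNH2, NaOAc, DME/H2O, reflux
Reagents that add atoms: none
Why: Diimide reduction; diimide released from the sulfonyl hydrazide transfers two hydrogens to the C=C bond in a concerted step and leaves the aryl iodide, benzyl ether and silyl ether alone, which palladium and hydrogen would not.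

Step 7
Reactants: 11 2-fluoro-3-methoxybenzaldehyde
Product: 12 1-ethynyl-2-fluoro-3-methoxybenzene
Conditions: dimethyl (1-diazo-2-oxopropyl)phosphonate, K2CO3, MeOH, 0 °C to rt
Reagents that add atoms: dimethyl (1-diazo-2-oxopropyl)phosphonate, CC(=O)C(=[N+]=[N-])P(=O)(OC)OC
Why: Seyferth–Gilbert homologation in the Ohira–Bestmann form; the diazophosphonate anion made in situ condenses with the aldehyde, and loss of phosphate and nitrogen followed by a 1,2-hydrogen shift gives the terminal alkyne at a temperature where methoxide does not displace the fluoride.

Step 8
Reactants: 10 [3-{2-[4-(benzyloxy)-3-(4-iodophenoxy)phenyl]ethyl}phenoxy]tri(propan-2-yl)silane; 12 1-ethynyl-2-fluoro-3-methoxybenzene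
Product: 13 {3-[2-(4-(benzyloxy)-3-{4-[(2-fluoro-3-methoxyphenyl)ethynyl]phenoxy}phenyl)ethyl]phenoxy}tri(propan-2-yl)silane
Conditions: PdCl2(PPh3)2 (cat.), CuI (cat.), Et3N, THF, rt, argon
Reagents that add atoms: none
Why: Sonogashira coupling; zerovalent palladium inserts into the C–I bond at room temperature while the C–F bond is inert, and the copper acetylide transfers the alkyne.

Step 9
Reactants: 13 {3-[2-(4-(benzyloxy)-3-{4-[(2-fluoro-3-methoxyphenyl)ethynyl]phenoxy}phenyl)ethyl]phenoxy}tri(propan-2-yl)silane
Product: 14 1-(2-fluoro-3-methoxyphenyl)-2-{4-[2-(benzyloxy)-5-(2-{3-[tri(propan-2-yl)silyloxy]phenyl}ethyl)phenoxy]phenyl}ethane-1,2-dione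
Conditions: PdCl2 (10 mol%), DMSO, 140 °C
Reagents that add atoms: dimethyl sulfoxide, CS(C)=O
Why: Oxidation of a diaryl alkyne to a benzil with divalent palladium and DMSO as oxygen donor (oxypalladation of the coordinated alkyne by sulfoxide oxygen, twice, with release of dimethyl sulfide); ethers and benzylic CH2 groups are not attacked, and any silyl loss here would only anticipate step 10.

Step 10
Reactants: 14 1-(2-fluoro-3-methoxyphenyl)-2-{4-[2-(benzyloxy)-5-(2-{3-[tri(propan-2-yl)silyloxy]phenyl}ethyl)phenoxy]phenyl}ethane-1,2-dione
Product: 15 1-(2-fluoro-3-methoxyphenyl)-2-(4-{2-(benzyloxy)-5-[2-(3-hydroxyphenyl)ethyl]phenoxy}phenyl)ethane-1,2-dione (seco fluoro benzil with free ring B phenol)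
Conditions: TBAF, AcOH, THF, 0 °C
Reagents that add atoms: none
Why: Fluoride-driven cleavage of an aryl silyl ether; the acetic acid buffer keeps the liberated phenol protonated, so neither intermolecular SNAr nor base chemistry at the diketone can start, and the benzyl ether is untouched.

Step 11
Reactants: 15 1-(2-fluoro-3-methoxyphenyl)-2-(4-{2-(benzyloxy)-5-[2-(3-hydroxyphenyl)ethyl]phenoxy}phenyl)ethane-1,2-dione
Product: 16 macrocyclic benzil, O-benzyl (18-membered ring; ring A C2–O–ring B bond formed; ring C benzyl ether retained)
Conditions: K2CO3 (5 equiv), 4 Å MS, DMF, 80 °C, 15 added by syringe pump (final concentration about 1 mM)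
Reagents that add atoms: none
Why: Carbonate deprotonates the ring B phenol, the phenoxide adds to the fluorine-bearing carbon of ring A to give a Meisenheimer anion whose charge is delocalised into the ortho ketone, and loss of fluoride restores the arene (addition–elimination). The closest known reaction type is the intramolecular SNAr cycloetherification of phenoxides onto carbonyl- or nitro-activated aryl fluorides, which delivers macrocyclic diaryl ethers. The one new ring is the 18-membered macrocycle, closed end to end by C–O bond formation under pseudo-high dilution, with four rigid arenes limiting the entropic penalty. No stereocentre is created. Ring closure is secured over oligomerisation by the slow addition, and fluoride is displaced in preference to the para-aryloxy group on ring D because addition is rate-determining and is fastest at the C–F carbon, so a moderate temperature suffices. The diketone has no enolisable hydrogen, phenoxide addition to its carbonyls is reversible, and the sieves exclude hydroxide, which could otherwise trigger a benzilic acid rearrangement. The ring C oxygen stays benzylated so only one phenoxide exists, and the hindered ring A carbon is attacked by the unhindered ring B oxygen.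

Step 12
Reactants: 16 macrocyclic benzil, O-benzyl
Product: 17 target macrocycle CNP0309263.0
Conditions: H2 (4 bar), 10% Pd/C, AcOH, H2SO4 (cat.), 50 °C
Reagents that add atoms: none
Why: Acid-promoted catalytic hydrogenolysis of benzylic C–O bonds; each aryl ketone is hydrogenated to a benzylic carbinol whose protonated C–O bond is cleaved to CH2, the benzyl ether is cleaved in the same operation, and the diaryl ethers, the methyl ether and the arenes are stable to palladium under these conditions.

## Compound list

1 | 4-(benzyloxy)-3-hydroxybenzaldehyde | O=Cc1ccc(OCc2ccccc2)c(O)c1 | starting material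
2 | (4-iodophenyl)boronic acid | OB(O)c1ccc(I)cc1 | starting material
3 | 4-(benzyloxy)-3-(4-iodophenoxy)benzaldehyde | O=Cc1ccc(OCc2ccccc2)c(Oc2ccc(I)cc2)c1 | intermediate
4 | [4-(benzyloxy)-3-(4-iodophenoxy)phenyl]methanol | OCc1ccc(OCc2ccccc2)c(Oc2ccc(I)cc2)c1 | intermediate
5 | {[4-(benzyloxy)-3-(4-iodophenoxy)phenyl]methyl}triphenylphosphonium bromide | [Br-].c1ccc(cc1)[P+](Cc1ccc(OCc2ccccc2)c(Oc2ccc(I)cc2)c1)(c1ccccc1)c1ccccc1 | intermediate
6 | 3-hydroxybenzaldehyde | O=Cc1cccc(O)c1 | starting material
7 | 3-{[tri(propan-2-yl)silyl]oxy}benzaldehyde | CC(C)[Si](Oc1cccc(C=O)c1)(C(C)C)C(C)C | intermediate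
8 | phosphonium ylide from 5, {[4-(benzyloxy)-3-(4-iodophenoxy)phenyl]methylidene}triphenylphosphorane (not isolated) | c1ccc(cc1)P(=Cc1ccc(OCc2ccccc2)c(Oc2ccc(I)cc2)c1)(c1ccccc1)c1ccccc1 | intermediate
9 | [3-{2-[4-(benzyloxy)-3-(4-iodophenoxy)phenyl]ethenyl}phenoxy]tri(propan-2-yl)silane, E/Z mixture | CC(C)[Si](Oc1cccc(C=Cc2ccc(OCc3ccccc3)c(Oc3ccc(I)cc3)c2)c1)(C(C)C)C(C)C | intermediate
10 | [3-{2-[4-(benzyloxy)-3-(4-iodophenoxy)phenyl]ethyl}phenoxy]tri(propan-2-yl)silane | CC(C)[Si](Oc1cccc(CCc2ccc(OCc3ccccc3)c(Oc3ccc(I)cc3)c2)c1)(C(C)C)C(C)C | intermediate
11 | 2-fluoro-3-methoxybenzaldehyde | COc1cccc(C=O)c1F | starting material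
12 | 1-ethynyl-2-fluoro-3-methoxybenzene | COc1cccc(C#C)c1F | intermediate
13 | {3-[2-(4-(benzyloxy)-3-{4-[(2-fluoro-3-methoxyphenyl)ethynyl]phenoxy}phenyl)ethyl]phenoxy}tri(propan-2-yl)silane | COc1cccc(C#Cc2ccc(Oc3cc(CCc4cccc(O[Si](C(C)C)(C(C)C)C(C)C)c4)ccc3OCc3ccccc3)cc2)c1F | intermediate
14 | 1-(2-fluoro-3-methoxyphenyl)-2-{4-[2-(benzyloxy)-5-(2-{3-[tri(propan-2-yl)silyloxy]phenyl}ethyl)phenoxy]phenyl}ethane-1,2-dione | COc1cccc(C(=O)C(=O)c2ccc(Oc3cc(CCc4cccc(O[Si](C(C)C)(C(C)C)C(C)C)c4)ccc3OCc3ccccc3)cc2)c1F | intermediate
15 | 1-(2-fluoro-3-methoxyphenyl)-2-(4-{2-(benzyloxy)-5-[2-(3-hydroxyphenyl)ethyl]phenoxy}phenyl)ethane-1,2-dione (seco fluoro benzil, free ring B phenol) | COc1cccc(C(=O)C(=O)c2ccc(Oc3cc(CCc4cccc(O)c4)ccc3OCc3ccccc3)cc2)c1F | intermediate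
16 | macrocyclic benzil, O-benzyl (18-membered; diketone between rings D and A, benzyl ether on ring C) | COc1cccc2c1Oc1cccc(c1)CCc1ccc(OCc3ccccc3)c(c1)Oc1ccc(cc1)C(=O)C2=O | intermediate
17 | CNP0309263.0, macrocyclic bis(bibenzyl) with ring A methoxy and ring C hydroxyl | COc1cccc2c1Oc1cccc(c1)CCc1ccc(O)c(c1)Oc1ccc(cc1)CC2 | target

## Step count and risk

Total step count: 12. Longest linear sequence: 10 steps (1 → 3 → 4 → 5 → 9 → 10 → 13 → 14 → 15 → 16 → 17, that is steps 1, 2, 3, 5, 6, 8, 9, 10, 11 and 12).

Least certain steps:

Step 11 (key step). The most likely failure is chain growth by intermolecular etherification outrunning ring closure. The second is degradation of the 1,2-dicarbonyl unit by adventitious hydroxide (benzilic acid type rearrangement or C–C cleavage) during the long heating in base. Exchange of the aryloxy group para to the carbonyl on ring D is a further, lesser risk. The fallback moves the hindered ether formation to an intermolecular setting and closes the ring by carbonyl coupling instead. It sets out from 10 and 11 and returns to the route at 17.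
- Iodine–magnesium exchange on 10 with i-PrMgCl·LiCl in THF at −20 °C, then quenching with DMF, would give 4-{2-(benzyloxy)-5-[2-(3-{[tri(propan-2-yl)silyl]oxy}phenyl)ethyl]phenoxy}benzaldehyde F1.
- Buffered TBAF/AcOH would free the phenol 4-{2-(benzyloxy)-5-[2-(3-hydroxyphenyl)ethyl]phenoxy}benzaldehyde F2.
- Intermolecular SNAr of F2 with 11 (K2CO3, DMF, 100 °C, ordinary concentration, fluoride activated by the ortho aldehyde) would give the dialdehyde 2-(3-{2-[4-(benzyloxy)-3-(4-formylphenoxy)phenyl]ethyl}phenoxy)-3-methoxybenzaldehyde F3.
- McMurry coupling of F3 with low-valent titanium from TiCl4 and Zn (THF, pyridine, reflux, high dilution) would close the 18-membered ring as the macrocyclic stilbene F4.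
- Hydrogenation of F4 over Pd/C (H2, EtOAc/MeOH, rt) would saturate the olefin and remove the benzyl group to give 17.

Step 12. The most likely failure is stalling at the carbinol stage, that is incomplete hydrogenolysis of the benzylic C–O bond next to the ortho-flanked ring A. Forcing the conditions could start ring saturation. The fallback separates carbonyl reduction from C–O cleavage, sets out from 16 and returns at 17.
- NaBH4 in MeOH/THF at 0 °C would give the macrocyclic 1,2-diol F5 (mixture of diastereomers, configuration of no consequence).
- Ac2O, pyridine and DMAP would give the macrocyclic diacetate F6.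
- Hydrogenolysis of the two benzylic acetates and the benzyl ether (H2, Pd/C, AcOH/EtOAc, rt) would give 17.

Step 9. The most likely failure is incomplete dioxygenation of the hindered, ortho-fluorinated alkyne at one extreme, or oxidative C–C cleavage on prolonged heating at the other. Loss of the silyl group would be tolerable. The fallback replaces direct dioxygenation by hydration followed by oxidation of the activated methylene. It sets out from 13 and returns at 14.
- Hydration with Ph3PAuCl/AgOTf (cat.) in dioxane/H2O at 80 °C would give mainly the deoxybenzoin with the carbonyl next to ring D, F7, together with its regioisomer with the carbonyl next to ring A, F8.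
- Both converge when the α-methylene is oxidised with SeO2 in dioxane/H2O at reflux (Riley oxidation) to give 14.

Step 1. The most likely failure is sluggish arylation of the ortho-benzyloxy phenol, with protodeboronation and homocoupling of 2 consuming the boronic acid. The fallback uses an aryl halide electrophile under Ullmann conditions. It sets out from 1 and returns at 3. Compound 1 is coupled with an excess of 1,4-diiodobenzene (CuI as the monovalent copper source, N,N-dimethylglycine, Cs2CO3, dioxane, 90 °C); the excess suppresses double etherification. This fallback makes no compound outside the list, hence F0.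

## Further compounds

F1 | step 11 | 4-{2-(benzyloxy)-5-[2-(3-{[tri(propan-2-yl)silyl]oxy}phenyl)ethyl]phenoxy}benzaldehyde | CC(C)[Si](Oc1cccc(CCc2ccc(OCc3ccccc3)c(Oc3ccc(C=O)cc3)c2)c1)(C(C)C)C(C)C
F2 | step 11 | 4-{2-(benzyloxy)-5-[2-(3-hydroxyphenyl)ethyl]phenoxy}benzaldehyde | O=Cc1ccc(Oc2cc(CCc3cccc(O)c3)ccc2OCc2ccccc2)cc1
F3 | step 11 | 2-(3-{2-[4-(benzyloxy)-3-(4-formylphenoxy)phenyl]ethyl}phenoxy)-3-methoxybenzaldehyde | COc1cccc(C=O)c1Oc1cccc(CCc2ccc(OCc3ccccc3)c(Oc3ccc(C=O)cc3)c2)c1
F4 | step 11 | macrocyclic stilbene, O-benzyl (CH=CH between rings D and A, olefin geometry not fixed) | COc1cccc2c1Oc1cccc(c1)CCc1ccc(OCc3ccccc3)c(c1)Oc1ccc(cc1)C=C2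
F5 | step 12 | macrocyclic 1,2-diol, O-benzyl (mixture of diastereomers) | COc1cccc2c1Oc1cccc(c1)CCc1ccc(OCc3ccccc3)c(c1)Oc1ccc(cc1)C(O)C2O
F6 | step 12 | macrocyclic 1,2-diacetate, O-benzyl (mixture of diastereomers) | COc1cccc2c1Oc1cccc(c1)CCc1ccc(OCc3ccccc3)c(c1)Oc1ccc(cc1)C(OC(C)=O)C2OC(C)=O
F7 | step 9 | 2-(2-fluoro-3-methoxyphenyl)-1-{4-[2-(benzyloxy)-5-(2-{3-[tri(propan-2-yl)silyloxy]phenyl}ethyl)phenoxy]phenyl}ethan-1-one | COc1cccc(CC(=O)c2ccc(Oc3cc(CCc4cccc(O[Si](C(C)C)(C(C)C)C(C)C)c4)ccc3OCc3ccccc3)cc2)c1F
F8 | step 9 | 1-(2-fluoro-3-methoxyphenyl)-2-{4-[2-(benzyloxy)-5-(2-{3-[tri(propan-2-yl)silyloxy]phenyl}ethyl)phenoxy]phenyl}ethan-1-one | COc1cccc(C(=O)Cc2ccc(Oc3cc(CCc4cccc(O[Si](C(C)C)(C(C)C)C(C)C)c4)ccc3OCc3ccccc3)cc2)c1F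
F0 | step 1 | none | none
A1 | alternative 1 | methyl 4-{5-[2-(3-{[2-(1,3-dioxolan-2-yl)-6-methoxyphenyl]oxy}phenyl)acetyl]-2-[(tert-butyldimethylsilyl)oxy]phenoxy}benzoate | COC(=O)c1ccc(Oc2cc(C(=O)Cc3cccc(Oc4c(OC)cccc4C4OCCO4)c3)ccc2O[Si](C)(C)C(C)(C)C)cc1
A2 | alternative 1 | methyl 4-({1-(dimethylamino)-3-[(tert-butyldimethylsilyl)oxy]buta-1,3-dien-2-yl}oxy)benzoate | COC(=O)c1ccc(OC(=CN(C)C)C(=C)O[Si](C)(C)C(C)(C)C)cc1
A3 | alternative 1 | 1-{3-[2-(1,3-dioxolan-2-yl)-6-methoxyphenoxy]phenyl}but-3-yn-2-one | C#CC(=O)Cc1cccc(Oc2c(OC)cccc2C2OCCO2)c1
A4 | alternative 2 | bromo dichloro macrocycle (bromine ortho to the ring C hydroxyl, two chlorines flanking the ring D ether oxygen) | COc1cccc2c1Oc1cccc(c1)CCc1cc(Br)c(O)c(c1)Oc1c(Cl)cc(cc1Cl)CC2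
A5 | alternative 2 | 2,6-dibromo-4-[2-(3-{2-[2-(3,5-dichloro-4-hydroxyphenyl)ethyl]-6-methoxyphenoxy}phenyl)ethyl]phenol | COc1cccc(CCc2cc(Cl)c(O)c(Cl)c2)c1Oc1cccc(CCc2cc(Br)c(O)c(Br)c2)c1
A6 | alternative 3 | O-isopropyl ether of the target macrocycle | COc1cccc2c1Oc1cccc(c1)CCc1ccc(OC(C)C)c(c1)Oc1ccc(cc1)CC2
A7 | alternative 3 | 20-membered macrocyclic bis(benzyl sulfide), O-isopropyl | COc1cccc2c1Oc1cccc(c1)CSCc1ccc(OC(C)C)c(c1)Oc1ccc(cc1)CSC2
A8 | alternative 3 | 1-(bromomethyl)-2-[3-(bromomethyl)phenoxy]-3-methoxybenzene | COc1cccc(CBr)c1Oc1cccc(CBr)c1
A9 | alternative 3 | {4-(propan-2-yloxy)-3-[4-(sulfanylmethyl)phenoxy]phenyl}methanethiol | CC(C)Oc1ccc(CS)cc1Oc1ccc(CS)cc1
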